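## Structural features

The target is an 18-membered macrolactone (counted through the oxazole nitrogen). A 2,4-disubstituted oxazole (C8–C10) is linked through the chain C11–C15 to a tetrahydrofuran (O, C16–C19), and through the E-trisubstituted alkene C6=C7, the allylic carbinol C5, the methyl-bearing C4 and the E-enoate C1–C3 to the C17 oxygen of the same ring. Every ring carbon is substituted: C16 carries the C15 methoxy chain, C17 the lactone oxygen, C18 a bromine, and C19 a methyl group plus the side chain C20–C25, a Z-alkene ending in an (S)-configured tertiary α-hydroxy acid. Five stereocentres stand in a row (C15 to C19), beside the isolated C13 methyl centre, the syn C4/C5 pair and the quaternary carbinol C24. Fragile points are the secondary bromide (a free C17 alkoxide trans to it would close an epoxide), the β-alkoxy relation between the ring oxygen and C21, the Z-alkene, the allylic alcohol conjugated through C6=C7 with the oxazole, and the enoate with its γ-stereocentre. The real difficulty is the ring: a quaternary C19 trans to the C16 chain across the ring oxygen, and bromine on the neopentyl-like C18, trans to the C17 oxygen and to C20. The key step uses the fact that C19 holds the ring oxygen, a methyl group and an allylic methylene (C20) right beside C18. That is the pattern left when an allyl ether oxygen on C16 adds to a carbenoid at C19 and the allyl group moves from oxygen to carbon, with the C18 ketone kept as the later site for bromine.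

## Logic of the disconnections

55 from 53: no skeletal bond is cut. The C5 silyl ether and the acetonide that masks both the C24 hydroxyl and the C25 acid fall in one mild aqueous acid step. The demand is that the allylic alcohol and the lactone survive.

53 from 52: C2=C3 is cut (intramolecular Horner–Wadsworth–Emmons). The hindered C17 oxygen is then acylated beforehand with a small acid instead of serving as nucleophile in the ring closure. The forward step needs mild base, high dilution and no epimerisation at C4.

52 from 41 and 51: C7–C8 is cut (Stille coupling). This splits the molecule into a complex northern half and a six-step southern piece, with the E-geometry of C6=C7 already fixed in 51. The coupling must join a 1-methylalkenylstannane to a heteroaryl triflate beside an aldehyde, a phosphonate and a secondary bromide.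

41 from 32 and 37 (through 39 and 40): C21=C22 is cut (Wittig), followed by exchange of the C17 silyl ether for the phosphonoacetate. The side chain with C24 then comes from 33 in four steps. The step must be Z-selective and must not open the β-alkoxy aldehyde.

32 from 23 (through 24, 25, 27, 28, 30): the oxazole is disconnected at N–C8 and O–C9, so that C10 is the old carboxyl carbon, nitrogen comes from an amide and C8/C9 from a two-carbon acyl unit. This gives the C8 triflate directly and needs no hydride or Grignard step on the advanced material. The terminal alkene stays as the masked C21 aldehyde. The primary C10 silyl ether must be cleaved beside the hindered C17 silyl ether. A triisopropylsilyl group at C10 could not be removed selectively, which is why both ethers are tert-butyldimethylsilyl.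

23 from 20 (through 21): the C18–Br bond is cut back to the C18 ketone. The forward route needs hydride delivery from the face of the C19 methyl group and then substitution with inversion at a neopentyl-type carbon.

20 from 19: O–C19 and C19–C20 are cut (oxonium ylide formation and [2,3]-shift). One ring, one quaternary stereocentre and the side-chain anchor are removed at once, leaving an acyclic allyl ether.

19 from 17: the C19 diazo group is taken off (diazo transfer onto the ethyl ketone). Diazoethane is avoided. Enolisation must go to the ethyl side only.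

17 from 13 (through 14, 15, 16): C17–C18 is cut to a propanoyl anion equivalent and a C17 acyl group, and the C17–H bond comes from reduction of the resulting ketone. Chelation to the C16 allyloxy oxygen should give the 16,17-anti relation.

13 from 6 and 7 (through 9, 10, 11): C15–C16 is cut (syn glycolate aldol). The 15,16-syn relation would be the contra-Felkin outcome of any addition to a C16 aldehyde bearing the C15 methoxy group. The bond is therefore made from the C15 aldehyde 7, which has no α-stereocentre, under auxiliary control. The allyl ether arrives with the glycolate, so no base-sensitive O-allylation of an aldol is needed. C10 is released by selective ozonolysis of the trisubstituted alkene.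

6 from 3 and 4, and 3 from 1 and 2: the N-acyl bond and the ether C–O bond are cut, which are routine.

37 from 33 (through 34, 35, 36): the P–C22 bond and the C22 oxidation state are adjusted. The two carboxyls of 33 are told apart by five-membered acetonide formation.

51 from 42 and 43 (through 45, 46, 47, 49, 50): C4–C5 is cut (syn propionate aldol on an ynal). The alkyne is the precursor of the E-alkenyl metal, with the metal placed on the methyl-bearing carbon.

## Other disconnections considered

Alternative 1: The cut is C6–C7, taken as an alkyne. In the forward sense the diyne A1 (methyl-capped alkynes on oxazole C8 and on C5) would close to the macrocyclic alkyne A2 with (Ph3SiO)3Mo≡C–C6H4OMe and loss of but-2-yne. Trans-hydrostannation and methyl cross-coupling would then turn C6≡C7 into the E-alkene with the C7 methyl group.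
- In favour: the catalyst should ignore the enoate, the bromide and isolated alkenes, and there is no E/Z question at ring closure. The halves are joined by a simple esterification.
- Against: the methyl group must end on C7, away from the C5 oxygen. Hydroxyl-directed trans-hydrometalation tends to place the metal next to the carbinol, so regiocontrol would rest on the silyl ether of A2 and is uncertain. The oxazole nitrogen next to the alkyne may bind molybdenum. A2 carries only a C21 silyl ether, so the side chain would be added after ring closure.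
- Comparison: as a ring closure it is at least the equal of the olefination in step 35, and better in that it avoids a bimolecular coupling of a hindered stannane. It is weaker in needing two more metal-mediated steps on the macrocycle. A1 still contains the bromotetrahydrofuran, so this cut competes with the endgame and not with step 12, and could be combined with it. The step count would be about the same.

Alternative 2: The cut is C1–C2 together with C1–O17. The E-vinyl iodide A3 with a free C17 hydroxyl would take up carbon monoxide under Pd(PPh3)4 and close to the protected macrolactone A4.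
- In favour: the lactone carbonyl carbon and the ring are made in one step, with no phosphonate and no acid activation. The E-geometry comes from the iodide, and the side chain is already complete.
- Against: the acylpalladium intermediate must be captured by the most hindered alcohol of the molecule in the ring-closing event, so oligomers and reduction are likely competitors. The base that is needed meets a free bromohydrin, which can close to an epoxide. Zerovalent palladium also meets a secondary bromide, and carbon monoxide has to be handled.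
- Comparison: in step economy it is better than the chosen endgame by about two steps. Mechanistically the chosen plan is safer, because the C17 oxygen is acylated intermolecularly with a small acid and the ring closes by C=C formation. This cut too is independent of how the tetrahydrofuran is made.

Alternative 3: The cut is O–C19 together with C18–Br. The homoallylic alcohol A5, with an E-trisubstituted alkene, would react with N-bromosuccinimide. The C16 hydroxyl would open the bromonium ion at C19 to give the bromotetrahydrofuran A6.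
- In favour: the ring, the bromine and the C18/C19 relation (anti addition to the E-alkene puts bromine cis to the methyl group) come in one step. No substitution at the neopentyl-type C18 is needed, which makes it better than the chosen plan on that point.
- Against: the closure is 5-endo. The face of bromonium formation is set only by C16 and C17 (substrate control). The E-alkene must be made geometrically pure. The C15 methoxy oxygen can compete for the bromonium ion. The C21 pivalate of A6 must later be unmasked and oxidised.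
- Comparison: it reaches the bromide in fewer steps than steps 12 to 14 and is better at C18. The chosen plan is better in how predictably the C19 quaternary centre is set against C16, and it keeps the C18 carbonyl as a handle.

Key step: step 12

Remarks on the chemistry: atoms are numbered as in the natural product, C1 (lactone carbonyl) to C25 (side-chain carboxyl), with oxazole carbons C8–C10. But-2-ynal (43) and 2-ethyl-1,3-dithiane are taken as purchasable; if 43 is not in stock it would be made from but-2-yn-1-ol with MnO2. The stereodescriptors of 19 and 20 were checked against 55 at C13, C15, C16, C17 and C19 and agree; the silyl groups differ from a triisopropylsilyl/tert-butyldimethylsilyl pair for the reason stated above.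

Step 1
Reactants: 1 allyl alcohol; 2 bromoacetic acid
Product: 3 2-(allyloxy)acetic acid
Conditions: NaH (2.2 equiv), THF, 0 °C → reflux; aq. HCl
Reagents that add atoms: none
Why: Williamson ether synthesis; the alkoxide displaces bromide from the carboxylate salt of 2.

Step 2
Reactants: 3 2-(allyloxy)acetic acid; 4 (R)-4-benzyl-1,3-oxazolidin-2-one
Product: 6 (R)-3-[2-(allyloxy)acetyl]-4-benzyl-1,3-oxazolidin-2-one, via mixed pivalic anhydride 5 (not isolated)
Conditions: t-BuCOCl, Et3N, THF, −20 °C; then 4, LiCl, rt
Reagents that add atoms: none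
Why: N-acylation of the oxazolidinone through the mixed anhydride; attack goes to the less hindered glycolyl carbonyl.

Step 3
Reactants: 6 (R)-3-[2-(allyloxy)acetyl]-4-benzyl-1,3-oxazolidin-2-one; 7 (S)-citronellal
Product: 9 syn-aldol adduct (R)-4-benzyl-3-[(2R,3S,5S)-2-(allyloxy)-3-hydroxy-5,9-dimethyldec-8-enoyl]-1,3-oxazolidin-2-one, via dibutylboron Z-enolate 8 (not isolated)
Conditions: Bu2BOTf, Et3N, CH2Cl2, −78 → 0 °C; then 7, −78 → 0 °C; MeOH, pH 7 buffer, H2O2
Reagents that add atoms: none
Why: Evans syn glycolate aldol through a Zimmerman–Traxler transition state; the (R)-auxiliary should set C16 (R) and C15 (S) with the 15,16-syn relation, and the aldehyde has no α-stereocentre to oppose it. The C16 allyl ether is in place from this step on.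

Step 4
Reactants: 9 syn-aldol adduct
Product: 10 (2R,3S,5S)-2-(allyloxy)-3-hydroxy-N-methoxy-N,5,9-trimethyldec-8-enamide
Conditions: MeNHOMe·HCl, AlMe3, THF, −20 °C → rt
Reagents that add atoms: N,O-dimethylhydroxylamine hydrochloride, CNOC.Cl
Why: Aluminium-amide transamination of the imide, helped by the free β-hydroxyl; the auxiliary 4 is recovered.

Step 5
Reactants: 10 Weinreb amide
Product: 11 (2R,3S,5S)-2-(allyloxy)-N,3-dimethoxy-N,5,9-trimethyldec-8-enamide
Conditions: NaH, MeI, THF/DMF, 0 °C
Reagents that add atoms: iodomethane, CI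
Why: Williamson O-methylation of the C15 alkoxide; an amide enolate is a poor leaving group, so retro-aldol cleavage should be slow at 0 °C.

Step 6
Reactants: 11 C15 methyl ether
Product: 13 (2R,3S,5S)-2-(allyloxy)-8-hydroxy-N,3-dimethoxy-N,5-dimethyloctanamide, via C10 aldehyde 12 (not isolated)
Conditions: O3, CH2Cl2/MeOH, −78 °C (Sudan Red 7B end point); then NaBH4, −78 → 0 °C
Reagents that add atoms: ozone, [O-][O+]=O
Why: Selective ozonolysis; the electron-rich trisubstituted alkene reacts much faster than the inductively deactivated allyl ether alkene. Borohydride reduces the aldehyde and leaves the Weinreb amide.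

Step 7
Reactants: 13 hydroxy Weinreb amide
Product: 14 (2R,3S,5S)-2-(allyloxy)-1-(2-ethyl-1,3-dithian-2-yl)-8-hydroxy-3-methoxy-5-methyloctan-1-one
Conditions: 2-ethyl-1,3-dithiane, n-BuLi, THF, −30 °C; then 13, −78 → −30 °C
Reagents that add atoms: 2-ethyl-1,3-dithiane, CCC1SCCCS1
Why: Acyl anion (Corey–Seebach) addition to a Weinreb amide; the chelated tetrahedral intermediate stops at the ketone, and one extra equivalent of the lithiated dithiane is used up by the free hydroxyl.

Step 8
Reactants: 14 acyl dithiane
Product: 15 (1R,2S,3S,5S)-2-(allyloxy)-1-(2-ethyl-1,3-dithian-2-yl)-3-methoxy-5-methyloctane-1,8-diol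
Conditions: Zn(BH4)2, Et2O, −20 °C
Reagents that add atoms: none
Why: Chelation-controlled reduction (Cram chelate model): zinc bridges the C17 carbonyl and the C16 allyloxy oxygen and hydride enters anti to the C15 chain, which should give the 16,17-anti alcohol (C17 R).

Step 9
Reactants: 15 diol
Product: 16 (1R,2R,3S,5S)-2-(allyloxy)-1,8-bis(tert-butyldimethylsilyloxy)-1-(2-ethyl-1,3-dithian-2-yl)-3-methoxy-5-methyloctane
Conditions: TBSOTf, 2,6-lutidine, CH2Cl2, −78 → 0 °C
Reagents that add atoms: tert-butyldimethylsilyl triflate, CC(C)(C)[Si](C)(C)OS(=O)(=O)C(F)(F)F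
Why: Silylation of both hydroxyls with the reactive silyl triflate; a silyl group at C17-O offers no activated C–H bond to the later carbenoid.

Step 10
Reactants: 16 bis-silyl ether
Product: 17 (4R,5R,6S,8S)-5-(allyloxy)-4,11-bis(tert-butyldimethylsilyloxy)-6-methoxy-8-methylundecan-3-one
Conditions: PhI(OCOCF3)2, MeCN/H2O (9:1), 0 °C
Reagents that add atoms: water, O
Why: Oxidative hydrolysis of the dithiane by the hypervalent iodine reagent; sulfur is oxidised far faster than the terminal alkene, and silyl ethers tolerate the short exposure.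

Step 11
Reactants: 17 ethyl ketone
Product: 19 (4R,5R,6S,8S)-5-(allyloxy)-4,11-bis(tert-butyldimethylsilyloxy)-2-diazo-6-methoxy-8-methylundecan-3-one, via trifluoroacetyl ketone 18 (not isolated)
Conditions: LiN(SiMe3)2, THF, −78 °C; CF3CO2CH2CF3; then p-ABSA, Et3N, H2O, MeCN, rt
Reagents that add atoms: 4-acetamidobenzenesulfonyl azide, CC(=O)Nc1ccc(cc1)S(=O)(=O)N=[N+]=[N-]
Why: Deacylative (Regitz-type) diazo transfer: kinetic enolisation on the ethyl side, away from the hindered silyloxy methine, then trifluoroacetylation and transfer with loss of the trifluoroacetyl group. This gives the methyl diazoketone without diazoethane.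

Step 12
Reactants: 19 C16 O-allyl methyl diazoketone
Product: 20 (2R,4R,5R)-2-allyl-4-(tert-butyldimethylsilyloxy)-5-[(1S,3S)-6-(tert-butyldimethylsilyloxy)-1-methoxy-3-methylhexyl]-2-methyldihydrofuran-3(2H)-one
Conditions: Cu(acac)2 (10 mol %), THF, reflux, slow addition of 19
Reagents that add atoms: none
Why: The copper complex decomposes the diazo group to an electrophilic copper carbenoid at C19, a lone pair of the C16 ether oxygen adds to it, and the resulting five-membered cyclic oxonium ylide undergoes a suprafacial [2,3]-sigmatropic shift that moves the allyl group from oxygen to C19. The closest known reaction type is the copper- or rhodium-catalysed oxonium ylide formation and [2,3]-rearrangement of allyl ethers of diazoketones to trans-2,5-disubstituted 2-allyl-tetrahydrofuran-3-ones. The one ring closes by O–C19 bond formation on the tether O–C16–C17–C18–C19, so the five-membered ylide is favoured over the four-membered one from the C17 oxygen and the six-membered one from the C15 methoxy oxygen. The new stereocentre C19 is controlled by C16: on the oxonium oxygen the allyl group sits trans to the C16 side chain and is delivered on that face, so C20 ends anti to C15 (19R) and the methyl group cis to the chain. The step needs ylide formation to beat 1,2-hydride migration from the C19 methyl group, C–H insertion and cyclopropanation. A copper catalyst should favour ylide formation over hydride shift better than a rhodium carboxylate, the silyl group on the C17 oxygen removes the activated C–H bonds an alkyl ether would offer, and the alkene of the allyl ether is too far for a strain-free cyclopropane. The methyl-substituted carbenoid is the less common case, so the step is treated as the main risk.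

Step 13
Reactants: 20 tetrahydrofuranone
Product: 21 (2R,3R,4S,5R)-2-allyl-4-(tert-butyldimethylsilyloxy)-5-[(1S,3S)-6-(tert-butyldimethylsilyloxy)-1-methoxy-3-methylhexyl]-2-methyltetrahydrofuran-3-ol
Conditions: LiBH(s-Bu)3, THF, −78 °C; NaOH, H2O2
Reagents that add atoms: none
Why: The bulky borohydride should attack the ring ketone from the face of the C19 methyl group and the C17 hydrogen, away from the allyl and silyloxy groups, giving the C18 alcohol cis to the C17 oxygen (18R).

Step 14
Reactants: 21 C18 alcohol
Product: 23 (2R,3S,4R,5R)-2-allyl-3-bromo-4-(tert-butyldimethylsilyloxy)-5-[(1S,3S)-6-(tert-butyldimethylsilyloxy)-1-methoxy-3-methylhexyl]-2-methyltetrahydrofuran, via C18 triflate 22 (not isolated)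
Conditions: Tf2O, pyridine, CH2Cl2, −20 → 0 °C; then Bu4NBr, rt → 35 °C
Reagents that add atoms: tetrabutylammonium bromide, CCCC[N+](CCCC)(CCCC)CCCC.[Br-]
Why: Sulfonylation, then SN2 displacement with inversion by a poorly solvated bromide, puts bromine trans to the C17 oxygen and cis to the C19 methyl group (18S). The five-membered ring and the very good leaving group are relied on to overcome the neopentyl-type hindrance.

Step 15
Reactants: 23 bromide
Product: 24 (4S,6S)-6-[(2R,3R,4S,5R)-5-allyl-4-bromo-3-(tert-butyldimethylsilyloxy)-5-methyltetrahydrofuran-2-yl]-6-methoxy-4-methylhexan-1-ol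
Conditions: HF·pyridine, pyridine, THF, 0 °C
Reagents that add atoms: none
Why: Selective desilylation; the primary silyl ether is far more accessible than the ring silyl ether flanked by C16 and C18.

Step 16
Reactants: 24 C10 alcohol
Product: 25 (4S,6S)-6-[(2R,3R,4S,5R)-5-allyl-4-bromo-3-(tert-butyldimethylsilyloxy)-5-methyltetrahydrofuran-2-yl]-6-methoxy-4-methylhexanoic acid
Conditions: TEMPO (cat.), PhI(OAc)2, MeCN/H2O, rt
Reagents that add atoms: water, O
Why: Nitroxyl-catalysed oxidation of the primary alcohol through the aldehyde hydrate to the acid; alkene, bromide and silyl ether are inert.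

Step 17
Reactants: 25 C10 acid
Product: 27 (4S,6S)-6-[(2R,3R,4S,5R)-5-allyl-4-bromo-3-(tert-butyldimethylsilyloxy)-5-methyltetrahydrofuran-2-yl]-6-methoxy-4-methylhexanamide, via mixed carbonic anhydride 26 (not isolated)
Conditions: i-BuOCOCl, N-methylmorpholine, THF, −15 °C; then NH3 (0.5 M in dioxane), 0 °C
Reagents that add atoms: ammonia, N
Why: Mixed-anhydride activation and ammonolysis; the hindered secondary bromide is not displaced by ammonia at 0 °C.

Step 18
Reactants: 27 primary amide
Product: 28 N-(2-bromoacetyl) derivative of amide 27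
Conditions: BrCH2COBr, pyridine, CH2Cl2, 0 °C → rt
Reagents that add atoms: bromoacetyl bromide, BrCC(=O)Br
Why: N-Acylation of the primary amide gives the imide that carries C8 and C9 of the oxazole.

Step 19
Reactants: 28 N-(bromoacetyl) amide
Product: 30 2-{(3S,5S)-5-[(2R,3R,4S,5R)-5-allyl-4-bromo-3-(tert-butyldimethylsilyloxy)-5-methyltetrahydrofuran-2-yl]-5-methoxy-3-methylpentyl}oxazol-4-yl triflate, via oxazol-4(5H)-one 29 (not isolated)
Conditions: i-Pr2NEt, CH2Cl2, 0 °C → rt; then Tf2O, −78 °C
Reagents that add atoms: triflic anhydride, O=S(=O)(OS(=O)(=O)C(F)(F)F)C(F)(F)F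
Why: Base-induced 5-exo-tet O-alkylation of the imide closes the oxazol-4(5H)-one, and its enol form is trapped as the aromatic 4-triflate. This is the known route from amides and α-haloacyl halides to oxazolones followed by enol triflation.

Step 20
Reactants: 30 oxazolyl triflate
Product: 32 C21 aldehyde (13S,15S,16R,17R,18S,19R), via 1,2,4-trioxolane 31 (not isolated)
Conditions: O3, CH2Cl2, −78 °C (Sudan Red 7B end point); then PPh3, −78 °C → rt
Reagents that add atoms: ozone, [O-][O+]=O
Why: Ozonolysis of the only alkene with reductive work-up; the electron-poor oxazolyl triflate should not react at the indicator end point. The β-alkoxy aldehyde is used at once.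

Step 21
Reactants: 33 (S)-citramalic acid
Product: 34 2-[(4S)-2,2,4-trimethyl-5-oxo-1,3-dioxolan-4-yl]acetic acid
Conditions: 2,2-dimethoxypropane, TsOH (cat.), rt
Reagents that add atoms: 2,2-dimethoxypropane, COC(C)(C)OC
Why: Acetalisation of the α-hydroxy acid unit as the five-membered dioxolanone leaves the other carboxyl free; the stereocentre is not touched.

Step 22
Reactants: 34 dioxolanone acid
Product: 35 (5S)-5-(2-hydroxyethyl)-2,2,5-trimethyl-1,3-dioxolan-4-one
Conditions: BH3·SMe2, THF, 0 °C → rt; MeOH quench
Reagents that add atoms: none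
Why: Borane reduces the free acid chemoselectively beside the dioxolanone carbonyl; the alcohol is used directly, without acid contact, so that it does not translactonise.

Step 23
Reactants: 35 hydroxyethyl dioxolanone
Product: 36 (5S)-5-(2-iodoethyl)-2,2,5-trimethyl-1,3-dioxolan-4-one
Conditions: I2, PPh3, imidazole, CH2Cl2, 0 °C → rt
Reagents that add atoms: iodine, II
Why: Appel-type iodination under imidazole buffering.

Step 24
Reactants: 36 iodide
Product: 37 triphenyl{2-[(4S)-2,2,4-trimethyl-5-oxo-1,3-dioxolan-4-yl]ethyl}phosphonium iodide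
Conditions: PPh3, MeCN, reflux
Reagents that add atoms: triphenylphosphine, c1ccc(cc1)P(c1ccccc1)c1ccccc1
Why: SN2 quaternisation of the primary iodide.

Step 25
Reactants: 32 C21 aldehyde; 37 phosphonium iodide
Product: 39 Z-alkene with dioxolanone side chain and C8 triflate (13S,15S,16R,17R,18S,19R,24S; 21Z), via phosphonium ylide 38 (not isolated)
Conditions: NaN(SiMe3)2, THF, −78 °C; then 32, −78 → 0 °C
Reagents that add atoms: none
Why: Wittig reaction of a non-stabilised ylide without lithium salts should give the Z-alkene; base is kept below one equivalent and the temperature low, so the β-alkoxy aldehyde does not eliminate and the triflate is not attacked.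

Step 26
Reactants: 39 Z-alkene
Product: 40 C17 alcohol (13S,15S,16S,17R,18S,19R,24S; 21Z; the C16 descriptor changes by priority only)
Conditions: HF·pyridine, THF, 0 °C → rt
Reagents that add atoms: none
Why: Fluoride desilylation under non-basic, water-free conditions, so that the bromohydrin does not close to an epoxide and the triflate and acetonide survive.

Step 27
Reactants: 40 C17 alcohol
Product: 41 C17 diethylphosphonoacetate (13S,15S,16R,17R,18S,19R,24S; 21Z)
Conditions: (EtO)2P(O)CH2CO2H, DCC, DMAP (cat.), CH2Cl2, 0 °C → rt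
Reagents that add atoms: diethylphosphonoacetic acid, CCOP(=O)(CC(=O)O)OCC
Why: Carbodiimide (Steglich) esterification of the hindered secondary alcohol with a small acid.

Step 28
Reactants: 42 (R)-4-benzyl-3-propionyl-1,3-oxazolidin-2-one; 43 but-2-ynal
Product: 45 (R)-4-benzyl-3-[(2R,3R)-3-hydroxy-2-methylhex-4-ynoyl]-1,3-oxazolidin-2-one, via dibutylboron Z-enolate 44 (not isolated)
Conditions: Bu2BOTf, Et3N, CH2Cl2, 0 °C; then 43, −78 → 0 °C; MeOH, pH 7 buffer, H2O2
Reagents that add atoms: none
Why: Evans syn aldol via the boron Z-enolate and a Zimmerman–Traxler transition state; the (R)-auxiliary should set the syn C4/C5 pair of the target.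

Step 29
Reactants: 45 aldol adduct
Product: 46 (R)-4-benzyl-3-[(2R,3R)-2-methyl-3-(triethylsilyloxy)hex-4-ynoyl]-1,3-oxazolidin-2-one
Conditions: TESOTf, 2,6-lutidine, CH2Cl2, −78 °C
Reagents that add atoms: triethylsilyl triflate, CC[Si](CC)(CC)OS(=O)(=O)C(F)(F)F
Why: Silylation of the propargylic alcohol; the triethylsilyl group is chosen because it can leave under mild acid at the end.

Step 30
Reactants: 46 silyl ether
Product: 47 (2S,3R)-2-methyl-3-(triethylsilyloxy)hex-4-yn-1-ol
Conditions: LiBH4, MeOH (1 equiv), Et2O, 0 °C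
Reagents that add atoms: none
Why: Reductive removal of the auxiliary at the exocyclic carbonyl; 4 is recovered.

Step 31
Reactants: 47 alkynol
Product: 49 (2S,3R,4E)-5-iodo-2-methyl-3-(triethylsilyloxy)hex-4-en-1-ol, via alkenylzirconocene chloride 48 (not isolated)
Conditions: Cp2Zr(H)Cl (2.5 equiv), THF, rt → 40 °C; then I2, 0 °C
Reagents that add atoms: iodine, II
Why: Hydrozirconation is a syn addition that, with excess reagent, settles zirconium on the less hindered, methyl-bearing alkyne carbon (C7); iodinolysis with retention gives the E-iodide. One equivalent of reagent is used up by the hydroxyl.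

Step 32
Reactants: 49 alkenyl iodide
Product: 50 (2S,3R,4E)-2-methyl-5-(tributylstannyl)-3-(triethylsilyloxy)hex-4-en-1-ol
Conditions: (Bu3Sn)2, Pd(PPh3)4 (cat.), i-Pr2NEt, toluene, 80 °C
Reagents that add atoms: hexabutylditin, CCCC[Sn](CCCC)(CCCC)[Sn](CCCC)(CCCC)CCCC
Why: Palladium-catalysed stannylation of an alkenyl iodide with retention of geometry; it avoids an alkyllithium and tolerates the free hydroxyl.

Step 33
Reactants: 50 stannyl alcohol
Product: 51 (2R,3R,4E)-2-methyl-5-(tributylstannyl)-3-(triethylsilyloxy)hex-4-enal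
Conditions: Dess–Martin periodinane, NaHCO3, CH2Cl2, 0 °C → rt
Reagents that add atoms: none
Why: Buffered Dess–Martin oxidation; mild enough for the alkenylstannane and the α-stereocentre.

Step 34
Reactants: 41 oxazolyl triflate phosphonoacetate; 51 stannyl aldehyde
Product: 52 open-chain C3 aldehyde with C17 phosphonoacetate (4R,5S,13S,15S,16R,17R,18S,19R,24S; 6E,21Z)
Conditions: Pd(PPh3)4 (cat.), Cu(O2C-2-C4H3S) (copper thiophene-2-carboxylate), [Bu4N][Ph2PO2], DMF, rt
Reagents that add atoms: none
Why: Stille coupling: zerovalent palladium inserts into the oxazolyl triflate, the copper carboxylate relays the hindered alkenyl group from tin, and reductive elimination with retention gives the E-trisubstituted alkene. The medium is neutral, so aldehyde and phosphonate should not yet react with each other.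

Step 35
Reactants: 52 open-chain aldehyde phosphonate
Product: 53 macrolactone with C5 triethylsilyl ether and side-chain acetonide (4S,5R,13S,15S,16R,17R,18S,19R,24S; 2E,6E,21Z)
Conditions: LiCl, i-Pr2NEt, MeCN, rt, high dilution (1 mM)
Reagents that add atoms: none
Why: Intramolecular Horner–Wadsworth–Emmons reaction under Masamune–Roush conditions; the lithium-chelated phosphonate is deprotonated by a weak amine base, which should spare the C4 stereocentre and the β-silyloxy group and give the E-enoate.

Step 36
Reactants: 53 protected macrolactone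
Product: 55 CNP0163177.2 (target), via C5 alcohol 54 (not isolated)
Conditions: AcOH/THF/H2O (3:1:1), 40 °C
Reagents that add atoms: water, O
Why: Mild aqueous acid first cleaves the secondary triethylsilyl ether and then hydrolyses the dioxolanone, an acetal of an α-hydroxy acid, to the free tertiary alcohol and carboxylic acid. A weak acid is chosen so that the allylic alcohol does not ionise.

## Compound list

1 | allyl alcohol | C=CCO | starting material
2 | bromoacetic acid | OC(=O)CBr | starting material
3 | 2-(allyloxy)acetic acid | C=CCOCC(=O)O | intermediate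
4 | (R)-4-benzyl-1,3-oxazolidin-2-one | O=C1OC[C@@H](Cc2ccccc2)N1 | starting material
5 | 2-(allyloxy)acetic pivalic anhydride | C=CCOCC(=O)OC(=O)C(C)(C)C | intermediate (not isolated)
6 | (R)-3-[2-(allyloxy)acetyl]-4-benzyl-1,3-oxazolidin-2-one | C=CCOCC(=O)N1[C@H](Cc2ccccc2)COC1=O | intermediate
7 | (S)-citronellal | CC(C)=CCC[C@H](C)CC=O | starting material
8 | dibutylboron Z-enolate of 6 | CCCCB(CCCC)O/C(=C\OCC=C)N1[C@H](Cc2ccccc2)COC1=O | intermediate (not isolated)
9 | (R)-4-benzyl-3-[(2R,3S,5S)-2-(allyloxy)-3-hydroxy-5,9-dimethyldec-8-enoyl]-1,3-oxazolidin-2-one | O=C(N1[C@H](Cc2ccccc2)COC1=O)[C@H](OCC=C)[C@@H](O)C[C@@H](C)CCC=C(C)C | intermediate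
10 | (2R,3S,5S)-2-(allyloxy)-3-hydroxy-N-methoxy-N,5,9-trimethyldec-8-enamide | CON(C)C(=O)[C@H](OCC=C)[C@@H](O)C[C@@H](C)CCC=C(C)C | intermediate
11 | (2R,3S,5S)-2-(allyloxy)-N,3-dimethoxy-N,5,9-trimethyldec-8-enamide | CON(C)C(=O)[C@H](OCC=C)[C@@H](OC)C[C@@H](C)CCC=C(C)C | intermediate
12 | (2R,3S,5S)-2-(allyloxy)-N,3-dimethoxy-N,5-dimethyl-8-oxooctanamide | CON(C)C(=O)[C@H](OCC=C)[C@@H](OC)C[C@@H](C)CCC=O | intermediate (not isolated)
13 | (2R,3S,5S)-2-(allyloxy)-8-hydroxy-N,3-dimethoxy-N,5-dimethyloctanamide | CON(C)C(=O)[C@H](OCC=C)[C@@H](OC)C[C@@H](C)CCCO | intermediate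
14 | (2R,3S,5S)-2-(allyloxy)-1-(2-ethyl-1,3-dithian-2-yl)-8-hydroxy-3-methoxy-5-methyloctan-1-one | CCC1(SCCCS1)C(=O)[C@H](OCC=C)[C@@H](OC)C[C@@H](C)CCCO | intermediate
15 | (1R,2S,3S,5S)-2-(allyloxy)-1-(2-ethyl-1,3-dithian-2-yl)-3-methoxy-5-methyloctane-1,8-diol | CCC1(SCCCS1)[C@H](O)[C@H](OCC=C)[C@@H](OC)C[C@@H](C)CCCO | intermediate
16 | (1R,2R,3S,5S)-2-(allyloxy)-1,8-bis(tert-butyldimethylsilyloxy)-1-(2-ethyl-1,3-dithian-2-yl)-3-methoxy-5-methyloctane | CCC1(SCCCS1)[C@H](O[Si](C)(C)C(C)(C)C)[C@H](OCC=C)[C@@H](OC)C[C@@H](C)CCCO[Si](C)(C)C(C)(C)C | intermediate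
17 | (4R,5R,6S,8S)-5-(allyloxy)-4,11-bis(tert-butyldimethylsilyloxy)-6-methoxy-8-methylundecan-3-one | CCC(=O)[C@H](O[Si](C)(C)C(C)(C)C)[C@H](OCC=C)[C@@H](OC)C[C@@H](C)CCCO[Si](C)(C)C(C)(C)C | intermediate
18 | (5R,6R,7S,9S)-6-(allyloxy)-5,12-bis(tert-butyldimethylsilyloxy)-1,1,1-trifluoro-7-methoxy-3,9-dimethyldodecane-2,4-dione (C3 epimers) | CC(C(=O)C(F)(F)F)C(=O)[C@H](O[Si](C)(C)C(C)(C)C)[C@H](OCC=C)[C@@H](OC)C[C@@H](C)CCCO[Si](C)(C)C(C)(C)C | intermediate (not isolated)
19 | (4R,5R,6S,8S)-5-(allyloxy)-4,11-bis(tert-butyldimethylsilyloxy)-2-diazo-6-methoxy-8-methylundecan-3-one | CC(=[N+]=[N-])C(=O)[C@H](O[Si](C)(C)C(C)(C)C)[C@H](OCC=C)[C@@H](OC)C[C@@H](C)CCCO[Si](C)(C)C(C)(C)C | intermediate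
20 | (2R,4R,5R)-2-allyl-4-(tert-butyldimethylsilyloxy)-5-[(1S,3S)-6-(tert-butyldimethylsilyloxy)-1-methoxy-3-methylhexyl]-2-methyldihydrofuran-3(2H)-one | CC(C)(C)[Si](C)(C)OCCC[C@H](C)C[C@H](OC)[C@H]1O[C@](C)(CC=C)C(=O)[C@@H]1O[Si](C)(C)C(C)(C)C | intermediate
21 | (2R,3R,4S,5R)-2-allyl-4-(tert-butyldimethylsilyloxy)-5-[(1S,3S)-6-(tert-butyldimethylsilyloxy)-1-methoxy-3-methylhexyl]-2-methyltetrahydrofuran-3-ol | CC(C)(C)[Si](C)(C)OCCC[C@H](C)C[C@H](OC)[C@H]1O[C@](C)(CC=C)[C@H](O)[C@@H]1O[Si](C)(C)C(C)(C)C | intermediate
22 | C18 triflate of 21 (2R,3R,4R,5R ring descriptors) | CC(C)(C)[Si](C)(C)OCCC[C@H](C)C[C@H](OC)[C@H]1O[C@](C)(CC=C)[C@H](OS(=O)(=O)C(F)(F)F)[C@@H]1O[Si](C)(C)C(C)(C)C | intermediate (not isolated)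
23 | (2R,3S,4R,5R)-2-allyl-3-bromo-4-(tert-butyldimethylsilyloxy)-5-[(1S,3S)-6-(tert-butyldimethylsilyloxy)-1-methoxy-3-methylhexyl]-2-methyltetrahydrofuran | CC(C)(C)[Si](C)(C)OCCC[C@H](C)C[C@H](OC)[C@H]1O[C@](C)(CC=C)[C@@H](Br)[C@@H]1O[Si](C)(C)C(C)(C)C | intermediate
24 | (4S,6S)-6-[(2R,3R,4S,5R)-5-allyl-4-bromo-3-(tert-butyldimethylsilyloxy)-5-methyltetrahydrofuran-2-yl]-6-methoxy-4-methylhexan-1-ol | OCCC[C@H](C)C[C@H](OC)[C@H]1O[C@](C)(CC=C)[C@@H](Br)[C@@H]1O[Si](C)(C)C(C)(C)C | intermediate
25 | (4S,6S)-6-[(2R,3R,4S,5R)-5-allyl-4-bromo-3-(tert-butyldimethylsilyloxy)-5-methyltetrahydrofuran-2-yl]-6-methoxy-4-methylhexanoic acid | OC(=O)CC[C@H](C)C[C@H](OC)[C@H]1O[C@](C)(CC=C)[C@@H](Br)[C@@H]1O[Si](C)(C)C(C)(C)C | intermediate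
26 | isobutyl carbonic anhydride of 25 | CC(C)COC(=O)OC(=O)CC[C@H](C)C[C@H](OC)[C@H]1O[C@](C)(CC=C)[C@@H](Br)[C@@H]1O[Si](C)(C)C(C)(C)C | intermediate (not isolated)
27 | (4S,6S)-6-[(2R,3R,4S,5R)-5-allyl-4-bromo-3-(tert-butyldimethylsilyloxy)-5-methyltetrahydrofuran-2-yl]-6-methoxy-4-methylhexanamide | NC(=O)CC[C@H](C)C[C@H](OC)[C@H]1O[C@](C)(CC=C)[C@@H](Br)[C@@H]1O[Si](C)(C)C(C)(C)C | intermediate
28 | N-(2-bromoacetyl) derivative of amide 27 | BrCC(=O)NC(=O)CC[C@H](C)C[C@H](OC)[C@H]1O[C@](C)(CC=C)[C@@H](Br)[C@@H]1O[Si](C)(C)C(C)(C)C | intermediate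
29 | 2-substituted oxazol-4(5H)-one from 28 (C11–C19 chain on C2) | O=C1COC(CC[C@H](C)C[C@H](OC)[C@H]2O[C@](C)(CC=C)[C@@H](Br)[C@@H]2O[Si](C)(C)C(C)(C)C)=N1 | intermediate (not isolated)
30 | 2-{(3S,5S)-5-[(2R,3R,4S,5R)-5-allyl-4-bromo-3-(tert-butyldimethylsilyloxy)-5-methyltetrahydrofuran-2-yl]-5-methoxy-3-methylpentyl}oxazol-4-yl triflate | FC(F)(F)S(=O)(=O)Oc1coc(CC[C@H](C)C[C@H](OC)[C@H]2O[C@](C)(CC=C)[C@@H](Br)[C@@H]2O[Si](C)(C)C(C)(C)C)n1 | intermediate
31 | 1,2,4-trioxolane (ozonide) of 30 at C21/C22 | FC(F)(F)S(=O)(=O)Oc1coc(CC[C@H](C)C[C@H](OC)[C@H]2O[C@](C)(CC3OCOO3)[C@@H](Br)[C@@H]2O[Si](C)(C)C(C)(C)C)n1 | intermediate (not isolated)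
32 | C21 aldehyde: 2-[(2R,3S,4R,5R)-3-bromo-4-(tert-butyldimethylsilyloxy)-5-{(1S,3S)-1-methoxy-3-methyl-5-[4-(triflyloxy)oxazol-2-yl]pentyl}-2-methyltetrahydrofuran-2-yl]acetaldehyde | FC(F)(F)S(=O)(=O)Oc1coc(CC[C@H](C)C[C@H](OC)[C@H]2O[C@](C)(CC=O)[C@@H](Br)[C@@H]2O[Si](C)(C)C(C)(C)C)n1 | intermediate
33 | (S)-citramalic acid | OC(=O)C[C@](C)(O)C(=O)O | starting material
34 | 2-[(4S)-2,2,4-trimethyl-5-oxo-1,3-dioxolan-4-yl]acetic acid | OC(=O)C[C@]1(C)OC(C)(C)OC1=O | intermediate
35 | (5S)-5-(2-hydroxyethyl)-2,2,5-trimethyl-1,3-dioxolan-4-one | OCC[C@]1(C)OC(C)(C)OC1=O | intermediate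
36 | (5S)-5-(2-iodoethyl)-2,2,5-trimethyl-1,3-dioxolan-4-one | ICC[C@]1(C)OC(C)(C)OC1=O | intermediate
37 | triphenyl{2-[(4S)-2,2,4-trimethyl-5-oxo-1,3-dioxolan-4-yl]ethyl}phosphonium iodide | C(C[C@]1(C)OC(C)(C)OC1=O)[P+](c1ccccc1)(c1ccccc1)c1ccccc1.[I-] | intermediate
38 | phosphonium ylide of 37 | C(C[C@]1(C)OC(C)(C)OC1=O)=P(c1ccccc1)(c1ccccc1)c1ccccc1 | intermediate (not isolated)
39 | Z-alkene: C8 triflate, C17 silyl ether, dioxolanone side chain (13S,15S,16R,17R,18S,19R,24S; 21Z) | FC(F)(F)S(=O)(=O)Oc1coc(CC[C@H](C)C[C@H](OC)[C@H]2O[C@](C)(C/C=C\C[C@]3(C)OC(C)(C)OC3=O)[C@@H](Br)[C@@H]2O[Si](C)(C)C(C)(C)C)n1 | intermediate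
40 | C17 alcohol of 39 (13S,15S,16S,17R,18S,19R,24S; 21Z) | FC(F)(F)S(=O)(=O)Oc1coc(CC[C@H](C)C[C@H](OC)[C@H]2O[C@](C)(C/C=C\C[C@]3(C)OC(C)(C)OC3=O)[C@@H](Br)[C@@H]2O)n1 | intermediate
41 | C17 diethylphosphonoacetate of 40 (13S,15S,16R,17R,18S,19R,24S; 21Z) | FC(F)(F)S(=O)(=O)Oc1coc(CC[C@H](C)C[C@H](OC)[C@H]2O[C@](C)(C/C=C\C[C@]3(C)OC(C)(C)OC3=O)[C@@H](Br)[C@@H]2OC(=O)CP(=O)(OCC)OCC)n1 | intermediate
42 | (R)-4-benzyl-3-propionyl-1,3-oxazolidin-2-one | CCC(=O)N1[C@H](Cc2ccccc2)COC1=O | starting material
43 | but-2-ynal | CC#CC=O | starting material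
44 | dibutylboron Z-enolate of 42 | CCCCB(CCCC)O/C(=C\C)N1[C@H](Cc2ccccc2)COC1=O | intermediate (not isolated)
45 | (R)-4-benzyl-3-[(2R,3R)-3-hydroxy-2-methylhex-4-ynoyl]-1,3-oxazolidin-2-one | CC#C[C@H](O)[C@@H](C)C(=O)N1[C@H](Cc2ccccc2)COC1=O | intermediate
46 | (R)-4-benzyl-3-[(2R,3R)-2-methyl-3-(triethylsilyloxy)hex-4-ynoyl]-1,3-oxazolidin-2-one | CC#C[C@H](O[Si](CC)(CC)CC)[C@@H](C)C(=O)N1[C@H](Cc2ccccc2)COC1=O | intermediate
47 | (2S,3R)-2-methyl-3-(triethylsilyloxy)hex-4-yn-1-ol | CC#C[C@H](O[Si](CC)(CC)CC)[C@@H](C)CO | intermediate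
48 | (E)-alkenylzirconocene chloride from 47 (zirconium on C7; hydroxyl drawn free) | C/C(=C\[C@H](O[Si](CC)(CC)CC)[C@@H](C)CO)[Zr](Cl)(C1C=CC=C1)C1C=CC=C1 | intermediate (not isolated)
49 | (2S,3R,4E)-5-iodo-2-methyl-3-(triethylsilyloxy)hex-4-en-1-ol | C/C(I)=C\[C@H](O[Si](CC)(CC)CC)[C@@H](C)CO | intermediate
50 | (2S,3R,4E)-2-methyl-5-(tributylstannyl)-3-(triethylsilyloxy)hex-4-en-1-ol | C/C(=C\[C@H](O[Si](CC)(CC)CC)[C@@H](C)CO)[Sn](CCCC)(CCCC)CCCC | intermediate
51 | (2R,3R,4E)-2-methyl-5-(tributylstannyl)-3-(triethylsilyloxy)hex-4-enal | C/C(=C\[C@H](O[Si](CC)(CC)CC)[C@@H](C)C=O)[Sn](CCCC)(CCCC)CCCC | intermediate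
52 | open-chain C3 aldehyde with C17 phosphonoacetate (4R,5S,13S,15S,16R,17R,18S,19R,24S; 6E,21Z) | O=C[C@H](C)[C@@H](O[Si](CC)(CC)CC)/C=C(C)/c1coc(CC[C@H](C)C[C@H](OC)[C@H]2O[C@](C)(C/C=C\C[C@]3(C)OC(C)(C)OC3=O)[C@@H](Br)[C@@H]2OC(=O)CP(=O)(OCC)OCC)n1 | intermediate
53 | macrolactone, C5 triethylsilyl ether, side-chain acetonide (4S,5R,13S,15S,16R,17R,18S,19R,24S; 2E,6E,21Z) | O=C1/C=C/[C@H](C)[C@@H](O[Si](CC)(CC)CC)/C=C(C)/c2coc(CC[C@H](C)C[C@H](OC)[C@H]3O[C@](C)(C/C=C\C[C@]4(C)OC(C)(C)OC4=O)[C@@H](Br)[C@@H]3O1)n2 | intermediate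
54 | macrolactone with free C5 hydroxyl and side-chain acetonide | O=C1/C=C/[C@H](C)[C@@H](O)/C=C(C)/c2coc(CC[C@H](C)C[C@H](OC)[C@H]3O[C@](C)(C/C=C\C[C@]4(C)OC(C)(C)OC4=O)[C@@H](Br)[C@@H]3O1)n2 | intermediate (not isolated)
55 | CNP0163177.2 (4S,5R,13S,15S,16R,17R,18S,19R,24S; 2E,6E,21Z) | CO[C@H]1C[C@@H](C)CCc2nc(co2)/C(C)=C/[C@H](O)[C@@H](C)/C=C/C(=O)O[C@@H]2[C@@H]1O[C@](C)(C/C=C\C[C@](C)(O)C(=O)O)[C@H]2Br | target

## Step count and least certain steps

Total step count: 36. Longest linear sequence: 26 steps (steps 1–20, 25–27 and 34–36); 24 from (S)-citronellal.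

Step 12 (key step). The copper carbenoid may suffer 1,2-hydride migration from the C19 methyl group, giving a vinyl ketone before the C16 oxygen captures it. The C15 methoxy oxygen may form a six-membered ylide reversibly, and the trans delivery of the allyl group may erode because the carbenoid carbon is substituted.
- Fallback: close the ring and introduce bromine together, with no carbenoid. It sets out from 13.
- Addition of the alkenyllithium made from (E)-1-iodo-2-methylpenta-1,4-diene and t-BuLi would give the dienone F1.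
- Chelation-controlled 1,2-reduction with Zn(BH4)2 would give the allylic alcohol F2, and TBSOTf the bis-silyl ether F3.
- N-Bromosuccinimide would then activate the E-trisubstituted alkene. The C16 allyl ether oxygen opens the bromonium ion at C19 in the 5-endo mode, and the allyl group is lost from the oxonium ion as N-allylsuccinimide.
- Anti addition to the E-alkene places bromine cis to the C19 methyl group, and the branch comes back to the route at 23. Its weak points are face selectivity under substrate control and competition from the C15 methoxy oxygen.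

Step 14. The neopentyl-type triflate may ionise faster than bromide attacks. This leads to 1,2-shift of a C19 substituent toward an oxygen-stabilised cation or to elimination toward C17, and substitution may simply be too slow.
- Fallback: the ring and the bromide would be made together by the bromoetherification branch described for step 12. It sets out from 13, comes back at 23, and needs no compound beyond those already listed there.

Step 8. Chelation between zinc, the ketone and the C16 ether oxygen may be incomplete, for instance through coordination to the dithiane sulfur atoms, and the non-chelated pathway would lower the 16,17-anti selectivity.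
- Fallback: reverse the order of bond formation at C17. It sets out from 13, which i-Bu2AlH would reduce to the α-allyloxy aldehyde F4.
- Addition of 2-ethyl-2-lithio-1,3-dithiane under Felkin–Anh control (the C16 oxygen anti to the incoming nucleophile) should give the same anti diol, coming back at 15.

Step 34. Transmetalation of the 1-methyl-substituted alkenylstannane is slow. Protodestannylation, homocoupling and loss of the aldehyde may overtake the cross-coupling.
- Fallback: change the organometallic partner. It sets out from 47 and 41.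
- Hydrozirconation of 47 (as in step 31, through 48), transmetalation to zinc with ZnCl2 and Negishi coupling with 41 under Pd(PPh3)4 would give the coupled primary alcohol F5.
- Dess–Martin oxidation of F5 comes back at 52. Zinc chloride triflate is formed beside F5.

## Further compounds

F1 | step 12 | (4E,7R,8S,10S)-7-(allyloxy)-13-hydroxy-8-methoxy-4,10-dimethyltrideca-1,4-dien-6-one | C=CC/C(C)=C/C(=O)[C@H](OCC=C)[C@@H](OC)C[C@@H](C)CCCO
F2 | step 12 | (4E,6S,7S,8S,10S)-7-(allyloxy)-8-methoxy-4,10-dimethyltrideca-1,4-diene-6,13-diol | C=CC/C(C)=C/[C@H](O)[C@H](OCC=C)[C@@H](OC)C[C@@H](C)CCCO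
F3 | step 12 | (4E,6S,7R,8S,10S)-7-(allyloxy)-6,13-bis(tert-butyldimethylsilyloxy)-8-methoxy-4,10-dimethyltrideca-1,4-diene | C=CC/C(C)=C/[C@H](O[Si](C)(C)C(C)(C)C)[C@H](OCC=C)[C@@H](OC)C[C@@H](C)CCCO[Si](C)(C)C(C)(C)C
F0 | step 14 | none | none
F4 | step 8 | (2R,3S,5S)-2-(allyloxy)-8-hydroxy-3-methoxy-5-methyloctanal | O=C[C@H](OCC=C)[C@@H](OC)C[C@@H](C)CCCO
F5 | step 34 | C3 primary alcohol corresponding to 52 (4S,5S,13S,15S,16R,17R,18S,19R,24S; 6E,21Z) | OC[C@H](C)[C@@H](O[Si](CC)(CC)CC)/C=C(C)/c1coc(CC[C@H](C)C[C@H](OC)[C@H]2O[C@](C)(C/C=C\C[C@]3(C)OC(C)(C)OC3=O)[C@@H](Br)[C@@H]2OC(=O)CP(=O)(OCC)OCC)n1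
A1 | alternative 1 | open-chain diyne ester with propynyl groups on oxazole C8 and on C5 | CC#C[C@H](O[Si](CC)(CC)CC)[C@@H](C)/C=C/C(=O)O[C@@H]1[C@H](O[C@](C)(CCO[Si](C(C)C)(C(C)C)C(C)C)[C@H]1Br)[C@@H](OC)C[C@@H](C)CCc1nc(C#CC)co1
A2 | alternative 1 | macrocyclic alkyne | CO[C@H]1C[C@@H](C)CCc2nc(co2)C#C[C@H](O[Si](CC)(CC)CC)[C@@H](C)/C=C/C(=O)O[C@@H]2[C@@H]1O[C@](C)(CCO[Si](C(C)C)(C(C)C)C(C)C)[C@H]2Br
A3 | alternative 2 | E-C2 vinyl iodide with free C17 hydroxyl | I/C=C/[C@H](C)[C@@H](O[Si](C)(C)C(C)(C)C)/C=C(C)/c1coc(CC[C@H](C)C[C@H](OC)[C@H]2O[C@](C)(C/C=C\C[C@]3(C)OC(C)(C)OC3=O)[C@@H](Br)[C@@H]2O)n1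
A4 | alternative 2 | protected macrolactone | O=C1/C=C/[C@H](C)[C@@H](O[Si](C)(C)C(C)(C)C)/C=C(C)/c2coc(CC[C@H](C)C[C@H](OC)[C@H]3O[C@](C)(C/C=C\C[C@]4(C)OC(C)(C)OC4=O)[C@@H](Br)[C@@H]3O1)n2
A5 | alternative 3 | E-trisubstituted homoallylic alcohol with C21 pivalate | CC(C)[Si](C(C)C)(C(C)C)OCCC[C@H](C)C[C@H](OC)[C@@H](O)[C@@H](O[Si](C)(C)C(C)(C)C)/C=C(C)/CCOC(=O)C(C)(C)C
A6 | alternative 3 | bromo-tetrahydrofuran with C21 pivalate | CC(C)[Si](C(C)C)(C(C)C)OCCC[C@H](C)C[C@H](OC)[C@H]1O[C@](C)(CCOC(=O)C(C)(C)C)[C@@H](Br)[C@@H]1O[Si](C)(C)C(C)(C)C
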